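**Assumptions (one line):** I read the target as benzylic (R), carbinol (S), with E-alkene and E-enone. I assume 2′,4′-dihydroxy-6′-methoxyacetophenone, methyl 3-(4-hydroxyphenyl)propanoate, 4-(methoxymethoxy)benzaldehyde and 1-bromo-4-(methoxymethoxy)benzene are purchasable. The pinene and BINOL enantiomers named below are the ones I expect to give the required senses. The benzylic sense in particular must be confirmed against the target's rotation or HPLC data.

## Retrosynthesis
1. Cleave the enone C=C (Claisen–Schmidt) to give a 3′-substituted 2′-hydroxy-4′,6′-dioxygenated acetophenone and MOM-protected 4-hydroxybenzaldehyde.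
2. Cleave the ArA–CH(Ar′)–CH=CH bond by enantioselective alkenylation of an o-quinone methide (chiral biphenol/boronate). This disconnects to an o-hydroxybenzhydrol and a chiral (E)-alkenyl-Bpin.
3. The benzhydrol comes from ArMgBr plus a 3-formyl acetophenone. That aldehyde comes from 2-OH-directed ortho-formylation of commercial 2′,4′-dihydroxy-6′-methoxyacetophenone.
4. The alkenyl-Bpin comes from cross-metathesis of vinyl-Bpin with an (S)-homoallylic alcohol, which is made by Brown allylation of 3-(4-MOMO-phenyl)propanal.
5. No ring is constructed, because all three arenes are present in commercial materials. The bonds made are the carbinol stereocentre (Brown), the benzylic C–C bond and stereocentre (o-QM alkenylation), and the enone (aldol condensation).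

## Route

**Step 1**
Reactants: 1, methyl 3-(4-hydroxyphenyl)propanoate
Product: 2, methyl 3-[4-(methoxymethoxy)phenyl]propanoate
Conditions: MOMCl, i-Pr2NEt, CH2Cl2, 0 °C → rt
Reagents that add atoms: chloromethyl methyl ether (MOMCl), COCCl
Why: Phenol O-alkylation under mild base masks the phenol for the Grignard/borane chemistry later, and the ester is untouched.

**Step 2**
Reactants: 2
Product: 3, 3-[4-(methoxymethoxy)phenyl]propanal
Conditions: DIBAL-H (1.1 equiv), CH2Cl2, –78 °C, 1 h; Rochelle salt workup
Reagents that add atoms: none
Why: Partial ester reduction stops at the aldehyde because the tetrahedral aluminium hemiacetal is stable at –78 °C. The MOM ether is inert, and no stereocentre is involved.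

**Step 3**
Reactants: 3
Product: 4, (S)-1-[4-(methoxymethoxy)phenyl]hex-5-en-3-ol
Conditions: B-allyldiisopinocampheylborane prepared from (–)-α-pinene, i.e. (+)-Ipc2B(allyl), Et2O, –78 °C, 3 h; then NaOH/H2O2, 0 °C
Reagents that add atoms: allylmagnesium bromide (the source of the allyl group in the Ipc2B-allyl reagent), C=CC[Mg]Br
Why: Asymmetric allylboration (Brown) goes through a Zimmerman–Traxler chair transition state with the aldehyde R group equatorial. The Ipc ligands fix the aldehyde face and set the carbinol as (S). The chiral borane is the stoichiometric source of chirality; its pinene enantiomer is chosen to give (S).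

**Step 4**
Reactants: 4, alcohol; 5, vinylboronic acid pinacol ester
Product: 6, (3S,5E)-1-[4-(methoxymethoxy)phenyl]-6-(4,4,5,5-tetramethyl-1,3,2-dioxaborolan-2-yl)hex-5-en-3-ol
Conditions: Grubbs II (5 mol %), CH2Cl2, 40 °C, 12 h, with 3 equiv of 5
Reagents that add atoms: none; the vinyl-Bpin is reactant 5
Why: Ru-catalysed cross-metathesis of a terminal alkene with vinyl-Bpin gives the thermodynamically favoured (E)-alkenylboronate and expels ethylene. The free secondary alcohol and MOM ether are tolerated, and the stereocentre is not involved.

**Step 5**
Reactants: 7, 2′,4′-dihydroxy-6′-methoxyacetophenone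
Product: 8, 1-[2-hydroxy-6-methoxy-4-(methoxymethoxy)phenyl]ethan-1-one
Conditions: MOMCl (1.1 equiv), i-Pr2NEt, CH2Cl2, 0 °C
Reagents that add atoms: MOMCl, COCCl
Why: The 2-OH is strongly H-bonded to the carbonyl, so the free 4-OH is alkylated selectively. This leaves only C3 with an ortho free OH for the following steps.

**Step 6**
Reactants: 8
Product: 9, 1-[3-formyl-2-hydroxy-6-methoxy-4-(methoxymethoxy)phenyl]ethan-1-one
Conditions: MgCl2 (anhydrous, 2 equiv), Et3N (4 equiv), (CH2O)n (6 equiv), THF, reflux, 6 h
Reagents that add atoms: paraformaldehyde, C=O (the formyl carbon)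
Why: This is the Mg-phenoxide-directed ortho-formylation (Casiraghi/Skattebøl type). It can only occur ortho to the free 2-OH, and C1 is blocked, so it is regiospecific at C3.

**Step 7**
Reactants: 9; 10, 1-bromo-4-(methoxymethoxy)benzene (converted to the Grignard with Mg, THF)
Product: 11, racemic 1-{2-hydroxy-3-[hydroxy(4-MOMO-phenyl)methyl]-6-methoxy-4-MOMO-phenyl}ethan-1-one
Conditions: 4-(MOMO)C6H4MgBr (3 equiv, from 10 and Mg in THF), THF, –78 → 0 °C; quench with pH 7 phosphate buffer
Reagents that add atoms: none; the aryl group comes from 10
Why: Grignard 1,2-addition to the aldehyde. Excess reagent first deprotonates the phenol, and the di-ortho-substituted acetophenone carbonyl is far less electrophilic than the aldehyde. The new carbinol is racemic, which does not matter because it is ionised to an achiral o-QM in the next step. A neutral workup avoids premature ionisation.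

**Step 8**
Reactants: 11; 6
Product: 12, (R)-benzylic, (S)-carbinol acetophenone, (3S,5E)-configured chain attached at C3′
Conditions: (S)-3,3′-Br2-BINOL (20 mol %), toluene, 4 Å MS, 50 °C, 48 h, with 1.5 equiv of 6
Reagents that add atoms: none; the alkenyl group comes from reactant 6
Why: The benzhydrol ionises through the o-hydroxyl, assisted by the boronate, to an achiral o-quinone methide; this ionisation is facile because the benzylic carbon is flanked by three O-donors. The chiral biphenol–alkenylboronate complex then delivers the (E)-alkenyl group to one face (Petasis-type o-QM alkenylation), so the racemic 11 converges on the (R) benzylic centre. The remote C5 alcohol stereocentre has little influence, so the catalyst controls the diastereomer ratio, and the minor diastereomer is removed by chromatography. The alkene geometry is transferred stereospecifically.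

**Step 9**
Reactants: 12; 13, 4-(methoxymethoxy)benzaldehyde
Product: 14, fully MOM-protected chalcone
Conditions: KOH (50% aq.), EtOH, rt, 48 h
Reagents that add atoms: none; the aryl enone unit comes from 13
Why: Claisen–Schmidt aldol condensation by enolate addition then E1cB dehydration gives the E-enone. MOM ethers, the free secondary alcohol and the E-alkene survive. The diaryl allylic C–H is not acidic enough to epimerise under these conditions, and no α-H is adjacent to it.

**Step 10**
Reactants: 14
Product: 15, epicalyxin B
Conditions: 3 M HCl–MeOH (1:5), 40 °C, 3 h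
Reagents that add atoms: none; H is the only atom added in net terms, and the MOM groups leave as CH2(OMe)2
Why: Acidolysis of the four aryl MOM acetals. The chelated 2′-OH chalcone with 6′-OMe is reluctant to cyclise to the flavanone under mild acid, and neither stereocentre is touched.

## Compound list
1 | methyl 3-(4-hydroxyphenyl)propanoate | COC(=O)CCc1ccc(O)cc1 | starting material
2 | methyl 3-[4-(methoxymethoxy)phenyl]propanoate | COC(=O)CCc1ccc(OCOC)cc1 | intermediate
3 | 3-[4-(methoxymethoxy)phenyl]propanal | O=CCCc1ccc(OCOC)cc1 | intermediate
4 | (S)-1-[4-(methoxymethoxy)phenyl]hex-5-en-3-ol | C=CC[C@@H](O)CCc1ccc(OCOC)cc1 | intermediate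
5 | vinylboronic acid pinacol ester | C=CB1OC(C)(C)C(C)(C)O1 | starting material
6 | (3S,5E)-1-[4-(methoxymethoxy)phenyl]-6-(Bpin)hex-5-en-3-ol | CC1(C)OB(/C=C/C[C@@H](O)CCc2ccc(OCOC)cc2)OC1(C)C | intermediate
7 | 2′,4′-dihydroxy-6′-methoxyacetophenone | CC(=O)c1c(O)cc(O)cc1OC | starting material
8 | 1-[2-hydroxy-6-methoxy-4-(methoxymethoxy)phenyl]ethanone | CC(=O)c1c(O)cc(OCOC)cc1OC | intermediate
9 | 1-[3-formyl-2-hydroxy-6-methoxy-4-(methoxymethoxy)phenyl]ethanone | CC(=O)c1c(O)c(C=O)c(OCOC)cc1OC | intermediate
10 | 1-bromo-4-(methoxymethoxy)benzene | COCOc1ccc(Br)cc1 | starting material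
11 | racemic o-hydroxybenzhydrol (bis-MOM) | CC(=O)c1c(O)c(C(O)c2ccc(OCOC)cc2)c(OCOC)cc1OC | intermediate
12 | tri-MOM acetophenone, (R)-benzylic, (S)-carbinol | COc1cc(OCOC)c([C@H](/C=C/C[C@@H](O)CCc2ccc(OCOC)cc2)c2ccc(OCOC)cc2)c(O)c1C(C)=O | intermediate
13 | 4-(methoxymethoxy)benzaldehyde | COCOc1ccc(C=O)cc1 | starting material
14 | tetra-MOM chalcone | COc1cc(OCOC)c([C@H](/C=C/C[C@@H](O)CCc2ccc(OCOC)cc2)c2ccc(OCOC)cc2)c(O)c1C(=O)/C=C/c1ccc(OCOC)cc1 | intermediate
15 | epicalyxin B | COc1cc(O)c([C@H](/C=C/C[C@@H](O)CCc2ccc(O)cc2)c2ccc(O)cc2)c(O)c1C(=O)/C=C/c1ccc(O)cc1 | target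

**Total steps:** 10. **Longest linear sequence:** 7 (1 → 2 → 3 → 4 → 6 → 12 → 14 → 15, i.e. Steps 1–4 and 8–10).

## Three steps most likely to fail
1. **Step 8 (enantioselective o-QM alkenylation).** The o-QM is very stabilised, so background non-selective reaction or low ee/dr is possible, and the catalyst sense is unproven for this substrate. Fallback: run the reaction with an achiral promoter (racemic BINOL or a simple Lewis acid). The benzylic epimers are then diastereomers because the carbinol is already (S), so they can be separated by preparative HPLC and the (R,S) isomer carried forward.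
2. **Step 6 (ortho-formylation) and the linked benzhydrol Step 7.** The electron-poor, chelated 2-hydroxyacetophenone may formylate poorly, and the electron-rich benzhydrol may be prone to ionisation or dimerisation. Fallback: skip both steps and run a three-component Petasis-type coupling of 8, 13 and 6 with the chiral biphenol catalyst, generating the o-QM in situ from phenol and aldehyde.
3. **Step 10 (MOM removal on the chalcone).** Acid may cause flavanone cyclisation or partial alkene/alcohol side reactions. Fallback: reorder so the MOM groups are removed at the acetophenone stage (from 12, where no enone can cyclise), then finish with Claisen–Schmidt condensation using 4-hydroxybenzaldehyde and excess LiOH or KOH in aqueous EtOH.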